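Ring C of the target holds a hydroxyl at C3 beside the C4 aryl ketone. This acyloin unit is disconnected by a retro-ketol shift to a ring-contracted 2-aryl-2,3-dihydrobenzofuran whose C3 carries both a hydroxyl and a formyl group. In the forward sense a single 1,2-shift of C2 to the formyl carbon makes the C2–C3 bond, widens the furan to ring C, turns the old carbinol carbon into the C4 ketone and creates the C3 carbinol, with C2 keeping its configuration. The precursor is the (2R,3S)-hydroxy aldehyde 13, with 4-methoxy and two silyl ethers, made by enantioselective carbenoid C–H insertion. The reverse-prenyl group at C6 follows by Claisen shift from O5.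

Key step: step 10

Assumption: one enantiomer of Rh2(PTTL)4 is taken to deliver the (2S)-configured ester 10 by analogy with simpler benzyl aryl ethers; that enantiomer is chosen by trial on this substrate.

Abbreviation: TIPS = triisopropylsilyl.

Step 1
Reactants: 1 5-methoxyresorcinol; 2 methyl chlorooxoacetate
Product: 3 methyl 2-(2,4-dihydroxy-6-methoxyphenyl)-2-oxoacetate
Conditions: AlCl3 (2.5 equiv), CH2Cl2/MeNO2, 0 °C → rt; then ice-cold aq HCl
Reagents that add atoms: none
Why: Friedel–Crafts C-acylation of this doubly activated phenol should take place at the ring carbon para to one hydroxyl and ortho to the other (the carbon between the two aluminium aryloxides being the most crowded), and any 2,6-dihydroxy isomer is removed at this stage.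

Step 2
Reactants: 3 methyl 2-(2,4-dihydroxy-6-methoxyphenyl)-2-oxoacetate
Product: 4 methyl 2-[2-hydroxy-6-methoxy-4-(triisopropylsilyloxy)phenyl]-2-oxoacetate
Conditions: TIPSCl (1.05 equiv), imidazole, CH2Cl2, 0 °C
Reagents that add atoms: triisopropylsilyl chloride, CC(C)[Si](Cl)(C(C)C)C(C)C
Why: Selective O-silylation should occur at the 4-hydroxyl, which is the more acidic and unhindered one, while the 2-hydroxyl is held in a hydrogen bond to the keto group.

Step 3
Reactants: 5 4-hydroxybenzyl alcohol
Product: 6 4-(triisopropylsilyloxy)benzyl alcohol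
Conditions: NaH (1.0 equiv), THF, 0 °C; then TIPSCl (1.0 equiv), 0 °C → rt
Reagents that add atoms: triisopropylsilyl chloride, CC(C)[Si](Cl)(C(C)C)C(C)C
Why: One equivalent of base deprotonates only the phenol, and the phenoxide is silylated in preference to the neutral benzylic alcohol (chemoselective silyl ether formation).

Step 4
Reactants: 4 methyl 2-[2-hydroxy-6-methoxy-4-(triisopropylsilyloxy)phenyl]-2-oxoacetate; 6 4-(triisopropylsilyloxy)benzyl alcohol
Product: 7 methyl 2-[2-methoxy-4-(triisopropylsilyloxy)-6-{[4-(triisopropylsilyloxy)phenyl]methoxy}phenyl]-2-oxoacetate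
Conditions: PPh3, DIAD, THF, 0 °C → rt
Reagents that add atoms: none
Why: Mitsunobu etherification joins the only acidic hydroxyl of 4 to the activated primary benzylic alcohol under neutral conditions that spare both aryl silyl ethers and the keto ester.

Step 5
Reactants: 7 methyl 2-[2-methoxy-4-(triisopropylsilyloxy)-6-{[4-(triisopropylsilyloxy)phenyl]methoxy}phenyl]-2-oxoacetate
Product: 9 methyl 2-diazo-2-[2-methoxy-4-(triisopropylsilyloxy)-6-{[4-(triisopropylsilyloxy)phenyl]methoxy}phenyl]acetate, via tosylhydrazone 8 (not isolated)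
Conditions: TsNHNH2, toluene, 70 °C; then DBU, CH2Cl2, 0 °C → rt
Reagents that add atoms: p-toluenesulfonyl hydrazide, Cc1ccc(cc1)S(=O)(=O)NN
Why: The electrophilic keto group of the α-keto ester condenses with the hydrazide, and base-induced loss of sulfinate (Bamford–Stevens diazo formation) gives the aryl diazoacetate.

Step 6
Reactants: 9 methyl 2-diazo-2-[2-methoxy-4-(triisopropylsilyloxy)-6-{[4-(triisopropylsilyloxy)phenyl]methoxy}phenyl]acetate
Product: 10 methyl (2S,3R)-4-methoxy-6-(triisopropylsilyloxy)-2-[4-(triisopropylsilyloxy)phenyl]-2,3-dihydro-1-benzofuran-3-carboxylate (2,3-cis)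
Conditions: Rh2(PTTL)4 [dirhodium tetrakis(N-phthaloyl-tert-leucinate)] (1 mol %; catalyst enantiomer chosen for the 2S,3R ester), toluene, −60 °C
Reagents that add atoms: none
Why: Intramolecular 1,5 C–H insertion of the rhodium carbenoid into the benzylic ether methylene (activated by oxygen and by the p-silyloxyphenyl ring, unlike the primary methoxy C–H) closes the dihydrofuran, with the chiral carboxylate ligands choosing between the enantiotopic benzylic hydrogens to set C2 and the cis ester at C3.

Step 7
Reactants: 10 methyl (2S,3R)-4-methoxy-6-(triisopropylsilyloxy)-2-[4-(triisopropylsilyloxy)phenyl]-2,3-dihydro-1-benzofuran-3-carboxylate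
Product: 11 methyl (2R,3S)-3-hydroxy-4-methoxy-6-(triisopropylsilyloxy)-2-[4-(triisopropylsilyloxy)phenyl]-2,3-dihydro-1-benzofuran-3-carboxylate (hydroxyl trans to the C2 aryl group)
Conditions: KN(SiMe3)2 (KHMDS), THF, −78 °C; then 3-phenyl-2-(phenylsulfonyl)oxaziridine, −78 °C; AcOH quench
Reagents that add atoms: 3-phenyl-2-(phenylsulfonyl)oxaziridine (Davis oxaziridine), O=S(=O)(c1ccccc1)N1OC1c1ccccc1
Why: Davis enolate hydroxylation should deliver oxygen to the enolate face opposite the C2 aryl group, while ring opening by loss of the aryloxide is stereoelectronically disfavoured at −78 °C (the enolate p orbital lies orthogonal to the ring C–O bond), so C2 is untouched and only its descriptor changes.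

Step 8
Reactants: 11 methyl (2R,3S)-3-hydroxy-4-methoxy-6-(triisopropylsilyloxy)-2-[4-(triisopropylsilyloxy)phenyl]-2,3-dihydro-1-benzofuran-3-carboxylate
Product: 12 (2R,3R)-3-(hydroxymethyl)-4-methoxy-6-(triisopropylsilyloxy)-2-[4-(triisopropylsilyloxy)phenyl]-2,3-dihydro-1-benzofuran-3-ol
Conditions: LiBH4, THF, 0 °C → rt
Reagents that add atoms: none
Why: Borohydride reduction of the α-hydroxy ester, which is activated by chelation, gives the primary alcohol without touching the aryl silyl ethers or either stereocentre.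

Step 9
Reactants: 12 (2R,3R)-3-(hydroxymethyl)-4-methoxy-6-(triisopropylsilyloxy)-2-[4-(triisopropylsilyloxy)phenyl]-2,3-dihydro-1-benzofuran-3-ol
Product: 13 (2R,3S)-3-hydroxy-4-methoxy-6-(triisopropylsilyloxy)-2-[4-(triisopropylsilyloxy)phenyl]-2,3-dihydro-1-benzofuran-3-carbaldehyde
Conditions: SO3·pyridine, DMSO, iPr2NEt, CH2Cl2, 0 °C
Reagents that add atoms: none
Why: Parikh–Doering oxidation converts only the primary alcohol (the tertiary one cannot be oxidised and no glycol cleavage is expected), and its non-acidic medium avoids ionising the electron-rich benzylic carbinol; the aldehyde is used promptly.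

Step 10
Reactants: 13 (2R,3S)-3-hydroxy-4-methoxy-6-(triisopropylsilyloxy)-2-[4-(triisopropylsilyloxy)phenyl]-2,3-dihydro-1-benzofuran-3-carbaldehyde
Product: 14 (2R,3R)-3-hydroxy-5-methoxy-7-(triisopropylsilyloxy)-2-[4-(triisopropylsilyloxy)phenyl]chroman-4-one (5-O-methyl-7,4'-bis-O-TIPS-dihydrokaempferol)
Conditions: Sc(OTf)3 (10 mol %), 2,6-di-tert-butylpyridine (20 mol %), 4 Å MS, CH2Cl2, −20 °C → rt
Reagents that add atoms: none
Why: Proposed new method: Sc(OTf)3 should bind the tertiary hydroxyl and the formyl oxygen of 13 as a five-membered chelate, within which the C2–C3 σ bond shifts to the activated formyl carbon as the carbinol oxygen becomes the C4 carbonyl (an α-ketol, or acyloin, 1,2-shift); the closest known reaction type is the acid- or Lewis-acid-promoted ring expansion of 1-hydroxycycloalkanecarbaldehydes to 2-hydroxycycloalkanones. Ring C is formed by one-carbon ring enlargement and not by cyclisation: the former formyl carbon is inserted between C2 and the old carbinol carbon, while the O1–C2 bond and the bond from ring A to the new C4 are carried over unchanged. C2 migrates with retention, so the configuration set in step 6 is kept. The new C3 centre is fixed by the syn-chelated transition state, which, with the hydroxyl of 13 anti to the aryl group, places the new hydroxyl equatorial and trans to that aryl group (3R); being α to the ketone, it can in any case settle to the diequatorial 2,3-trans isomer. The step needs C2 to migrate rather than the ring A carbon C3a: C2 is an α-oxygenated, p-silyloxybenzylic carbon of high migratory aptitude, its departure leaves the developing carbonyl conjugated with the trioxygenated ring A, and the aryl ketone is the thermodynamic sink of a reversible shift. The buffered, anhydrous medium is chosen to keep ionisation of the tertiary benzylic hydroxyl (which would aromatise to a benzofuran) and heterolysis of C2–O1 in check.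

Step 11
Reactants: 14 (2R,3R)-3-hydroxy-5-methoxy-7-(triisopropylsilyloxy)-2-[4-(triisopropylsilyloxy)phenyl]chroman-4-one
Product: 15 (2R,3R)-3,5-dihydroxy-7-(triisopropylsilyloxy)-2-[4-(triisopropylsilyloxy)phenyl]chroman-4-one
Conditions: BCl3 (2.5 equiv), CH2Cl2, −78 → −30 °C; then H2O
Reagents that add atoms: none
Why: Chelation-controlled ether cleavage: boron bridges the C4 carbonyl and the 5-methoxy oxygen so that chloride removes only this methyl group, while the aryl silyl ethers survive at low temperature.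

Step 12
Reactants: 15 (2R,3R)-3,5-dihydroxy-7-(triisopropylsilyloxy)-2-[4-(triisopropylsilyloxy)phenyl]chroman-4-one; 16 prenyl alcohol
Product: 17 (2R,3R)-3-hydroxy-5-(3-methylbut-2-en-1-yloxy)-7-(triisopropylsilyloxy)-2-[4-(triisopropylsilyloxy)phenyl]chroman-4-one
Conditions: PPh3, DIAD, 16 (2 equiv), THF, 0 °C → rt
Reagents that add atoms: none
Why: Mitsunobu O-alkylation should engage the only phenol (5-OH) as the acidic partner and the unhindered primary allylic alcohol as the activated one, leaving the less acidic, hindered secondary 3-hydroxyl alone and giving the linear prenyl ether by direct displacement.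

Step 13
Reactants: 17 (2R,3R)-3-hydroxy-5-(3-methylbut-2-en-1-yloxy)-7-(triisopropylsilyloxy)-2-[4-(triisopropylsilyloxy)phenyl]chroman-4-one
Product: 18 (2R,3R)-3,5-dihydroxy-6-(2-methylbut-3-en-2-yl)-7-(triisopropylsilyloxy)-2-[4-(triisopropylsilyloxy)phenyl]chroman-4-one
Conditions: Eu(fod)3 [tris(6,6,7,7,8,8,8-heptafluoro-2,2-dimethyl-3,5-octanedionato)europium] (10 mol %), CHCl3, 55 °C
Reagents that add atoms: none
Why: Aromatic Claisen [3,3] rearrangement from O5 to C6, the only ortho carbon, installs the 1,1-dimethylallyl group with allylic inversion, and the mild europium-catalysed conditions with early interruption are chosen so that the dienone tautomerises to the chelated 5-hydroxyl before a second shift to C8 sets in.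

Step 14
Reactants: 18 (2R,3R)-3,5-dihydroxy-6-(2-methylbut-3-en-2-yl)-7-(triisopropylsilyloxy)-2-[4-(triisopropylsilyloxy)phenyl]chroman-4-one
Product: 19 (2R,3R)-3,5,7-trihydroxy-2-(4-hydroxyphenyl)-6-(2-methylbut-3-en-2-yl)chroman-4-one (CNP0527000.1)
Conditions: Bu4NF (TBAF)/AcOH (1:1, 2.5 equiv), THF, 0 °C
Reagents that add atoms: none
Why: Fluoride-mediated desilylation cleaves both aryl silyl ethers, and the acetic acid buffer protects the base-sensitive flavanonol centres C2 and C3 and the terminal alkene.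

Compound list
1 | 5-methoxyresorcinol | COc1cc(O)cc(O)c1 | starting material
2 | methyl chlorooxoacetate | COC(=O)C(=O)Cl | starting material
3 | methyl 2-(2,4-dihydroxy-6-methoxyphenyl)-2-oxoacetate | COC(=O)C(=O)c1c(O)cc(O)cc1OC | intermediate
4 | methyl 2-[2-hydroxy-6-methoxy-4-(triisopropylsilyloxy)phenyl]-2-oxoacetate | COC(=O)C(=O)c1c(O)cc(O[Si](C(C)C)(C(C)C)C(C)C)cc1OC | intermediate
5 | 4-hydroxybenzyl alcohol | OCc1ccc(O)cc1 | starting material
6 | 4-(triisopropylsilyloxy)benzyl alcohol | OCc1ccc(O[Si](C(C)C)(C(C)C)C(C)C)cc1 | intermediate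
7 | methyl 2-[2-methoxy-4-(triisopropylsilyloxy)-6-{[4-(triisopropylsilyloxy)phenyl]methoxy}phenyl]-2-oxoacetate | COC(=O)C(=O)c1c(OC)cc(O[Si](C(C)C)(C(C)C)C(C)C)cc1OCc1ccc(O[Si](C(C)C)(C(C)C)C(C)C)cc1 | intermediate
8 | N-tosylhydrazone of 7 | COC(=O)C(=NNS(=O)(=O)c1ccc(C)cc1)c1c(OC)cc(O[Si](C(C)C)(C(C)C)C(C)C)cc1OCc1ccc(O[Si](C(C)C)(C(C)C)C(C)C)cc1 | intermediate
9 | methyl 2-diazo-2-[2-methoxy-4-(triisopropylsilyloxy)-6-{[4-(triisopropylsilyloxy)phenyl]methoxy}phenyl]acetate | COC(=O)C(=[N+]=[N-])c1c(OC)cc(O[Si](C(C)C)(C(C)C)C(C)C)cc1OCc1ccc(O[Si](C(C)C)(C(C)C)C(C)C)cc1 | intermediate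
10 | methyl (2S,3R)-4-methoxy-6-(triisopropylsilyloxy)-2-[4-(triisopropylsilyloxy)phenyl]-2,3-dihydro-1-benzofuran-3-carboxylate | COC(=O)[C@@H]1c2c(OC)cc(O[Si](C(C)C)(C(C)C)C(C)C)cc2O[C@@H]1c1ccc(O[Si](C(C)C)(C(C)C)C(C)C)cc1 | intermediate
11 | methyl (2R,3S)-3-hydroxy-4-methoxy-6-(triisopropylsilyloxy)-2-[4-(triisopropylsilyloxy)phenyl]-2,3-dihydro-1-benzofuran-3-carboxylate | COC(=O)[C@]1(O)c2c(OC)cc(O[Si](C(C)C)(C(C)C)C(C)C)cc2O[C@@H]1c1ccc(O[Si](C(C)C)(C(C)C)C(C)C)cc1 | intermediate
12 | (2R,3R)-3-(hydroxymethyl)-4-methoxy-6-(triisopropylsilyloxy)-2-[4-(triisopropylsilyloxy)phenyl]-2,3-dihydro-1-benzofuran-3-ol | OC[C@]1(O)c2c(OC)cc(O[Si](C(C)C)(C(C)C)C(C)C)cc2O[C@@H]1c1ccc(O[Si](C(C)C)(C(C)C)C(C)C)cc1 | intermediate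
13 | (2R,3S)-3-hydroxy-4-methoxy-6-(triisopropylsilyloxy)-2-[4-(triisopropylsilyloxy)phenyl]-2,3-dihydro-1-benzofuran-3-carbaldehyde | O=C[C@]1(O)c2c(OC)cc(O[Si](C(C)C)(C(C)C)C(C)C)cc2O[C@@H]1c1ccc(O[Si](C(C)C)(C(C)C)C(C)C)cc1 | intermediate
14 | (2R,3R)-3-hydroxy-5-methoxy-7-(triisopropylsilyloxy)-2-[4-(triisopropylsilyloxy)phenyl]chroman-4-one | c1c(O[Si](C(C)C)(C(C)C)C(C)C)cc2c(c1OC)C(=O)[C@H](O)[C@@H](c3ccc(O[Si](C(C)C)(C(C)C)C(C)C)cc3)O2 | intermediate
15 | (2R,3R)-3,5-dihydroxy-7-(triisopropylsilyloxy)-2-[4-(triisopropylsilyloxy)phenyl]chroman-4-one | c1c(O[Si](C(C)C)(C(C)C)C(C)C)cc2c(c1O)C(=O)[C@H](O)[C@@H](c3ccc(O[Si](C(C)C)(C(C)C)C(C)C)cc3)O2 | intermediate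
16 | prenyl alcohol (3-methylbut-2-en-1-ol) | CC(C)=CCO | starting material
17 | (2R,3R)-3-hydroxy-5-(3-methylbut-2-en-1-yloxy)-7-(triisopropylsilyloxy)-2-[4-(triisopropylsilyloxy)phenyl]chroman-4-one | c1c(O[Si](C(C)C)(C(C)C)C(C)C)cc2c(c1OCC=C(C)C)C(=O)[C@H](O)[C@@H](c3ccc(O[Si](C(C)C)(C(C)C)C(C)C)cc3)O2 | intermediate
18 | (2R,3R)-3,5-dihydroxy-6-(2-methylbut-3-en-2-yl)-7-(triisopropylsilyloxy)-2-[4-(triisopropylsilyloxy)phenyl]chroman-4-one | C=CC(C)(C)c1c(O[Si](C(C)C)(C(C)C)C(C)C)cc2c(c1O)C(=O)[C@H](O)[C@@H](c1ccc(O[Si](C(C)C)(C(C)C)C(C)C)cc1)O2 | intermediate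
19 | (2R,3R)-3,5,7-trihydroxy-2-(4-hydroxyphenyl)-6-(2-methylbut-3-en-2-yl)chroman-4-one | C=CC(C)(C)c1c(O)cc2c(c1O)C(=O)[C@H](O)[C@@H](c1ccc(O)cc1)O2 | target

Total step count: 14. Longest linear sequence: 13 steps (1 to 19 through steps 1, 2 and 4–14; step 3 is a one-step side branch).

Steps most likely to fail

Step 10. The shift may take the wrong course: the ring A carbon may migrate in place of C2, the tertiary benzylic hydroxyl may ionise with aromatisation, or C2–O1 may open and erode the configuration at C2. The fallback uses the established chalcone epoxide route to trans-flavanonols; it sets out from 1 and returns at 14. Acetylation of 1 (AcOH, BF3·OEt2, 90 °C) should give 2,4-dihydroxy-6-methoxyacetophenone F1. Both phenols are capped (MOMCl, NaH, DMF) to give 6-methoxy-2,4-bis(methoxymethoxy)acetophenone F2. Claisen–Schmidt condensation with commercial 4-(methoxymethoxy)benzaldehyde (KOH, EtOH) gives (E)-1-[2-methoxy-4,6-bis(methoxymethoxy)phenyl]-3-[4-(methoxymethoxy)phenyl]prop-2-en-1-one F3. Juliá–Colonna epoxidation (poly-L-leucine, urea–H2O2, DBU, THF) gives [2-methoxy-4,6-bis(methoxymethoxy)phenyl][(2R,3S)-3-[4-(methoxymethoxy)phenyl]oxiran-2-yl]methanone F4. HCl in MeOH removes the three acetal groups, and the freed 2'-phenol opens the epoxide at the benzylic carbon with inversion to give 5-O-methyl-(2R,3R)-dihydrokaempferol F5. TIPSCl (2.2 equiv) and imidazole in DMF silylate the two phenols in preference to the secondary 3-hydroxyl and return 14.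

Step 6. The di-ortho-substituted aryl carbenoid is twisted out of conjugation, so enantiotopic discrimination may be poor and other carbenoid pathways (attack on ring B, dimerisation) may compete. The fallback sets out from 7, bypasses steps 5–7 and returns at 11. Irradiation of 7 (350 nm, degassed benzene) should bring about hydrogen transfer from the benzylic ether methylene to the excited keto group and closure of the resulting 1,5-biradical. This is the Norrish–Yang-type photocyclisation known for o-benzyloxyphenyl glyoxylates, and it gives racemic methyl 3-hydroxy-4-methoxy-6-(triisopropylsilyloxy)-2-[4-(triisopropylsilyloxy)phenyl]-2,3-dihydro-1-benzofuran-3-carboxylate F6. Preparative chromatography on a chiral stationary phase then supplies 11. A C3 epimer with the same 2R configuration would be equally usable, because C3 becomes the ketone carbon in step 10.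

Step 13. The sigmatropic sequence may run on: a Cope shift of the ortho dienone would move the allyl unit to C8, and prolonged heating could harm the flavanonol. The fallback sets out from 15 and returns at 18, forming the aryl–C(CH3)2 bond by cross-coupling in place of the rearrangement. Iodination ortho to the chelated 5-hydroxyl (N-iodosuccinimide, DMF, 0 °C) should give (2R,3R)-3,5-dihydroxy-6-iodo-7-(triisopropylsilyloxy)-2-[4-(triisopropylsilyloxy)phenyl]chroman-4-one F7. A branch-selective Suzuki–Miyaura coupling with prenylboronic acid pinacol ester (Pd(OAc)2, bulky biaryl dialkylphosphine, K3PO4, THF/H2O, 40 °C) then gives 18.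

Further compounds
F1 | step 10 | 2,4-dihydroxy-6-methoxyacetophenone | CC(=O)c1c(O)cc(O)cc1OC
F2 | step 10 | 6-methoxy-2,4-bis(methoxymethoxy)acetophenone | CC(=O)c1c(OCOC)cc(OCOC)cc1OC
F3 | step 10 | (E)-1-[2-methoxy-4,6-bis(methoxymethoxy)phenyl]-3-[4-(methoxymethoxy)phenyl]prop-2-en-1-one | COCOc1ccc(/C=C/C(=O)c2c(OCOC)cc(OCOC)cc2OC)cc1
F4 | step 10 | [2-methoxy-4,6-bis(methoxymethoxy)phenyl][(2R,3S)-3-[4-(methoxymethoxy)phenyl]oxiran-2-yl]methanone | O=C(c1c(OCOC)cc(OCOC)cc1OC)[C@@H]1O[C@H]1c1ccc(OCOC)cc1
F5 | step 10 | 5-O-methyl-(2R,3R)-dihydrokaempferol | c1c(O)cc2c(c1OC)C(=O)[C@H](O)[C@@H](c3ccc(O)cc3)O2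
F6 | step 6 | racemic methyl 3-hydroxy-4-methoxy-6-(triisopropylsilyloxy)-2-[4-(triisopropylsilyloxy)phenyl]-2,3-dihydro-1-benzofuran-3-carboxylate | COC(=O)C1(O)c2c(OC)cc(O[Si](C(C)C)(C(C)C)C(C)C)cc2OC1c1ccc(O[Si](C(C)C)(C(C)C)C(C)C)cc1
F7 | step 13 | (2R,3R)-3,5-dihydroxy-6-iodo-7-(triisopropylsilyloxy)-2-[4-(triisopropylsilyloxy)phenyl]chroman-4-one | Ic1c(O[Si](C(C)C)(C(C)C)C(C)C)cc2c(c1O)C(=O)[C@H](O)[C@@H](c1ccc(O[Si](C(C)C)(C(C)C)C(C)C)cc1)O2
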